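**Plan**
1. Target bonds cut, in retrosynthetic order: first C4–C4a and O1–C8a of the chroman together, giving a five-carbon C,O-dinucleophile and a 2-(benzofuran-2-yl)-p-benzoquinone 4-monoketal. Then the bond from benzofuran C2 to that ring (Negishi), then benzofuran C7–CMe2 (aromatic Claisen, back to a 6-O-prenyl ether).
2. Enabling feature: in the carbocycle of the chroman, phenol carbon C7 is para to C4a (which carries C4H2), and C8a (which carries O1) is an unsubstituted carbon β to C7. The ring is a p-quinone in disguise: C4a = free C=O, C7 = masked C=O, C8a = enone β-carbon, C5 = α-carbon blocked by the benzofuran.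
3. Helpers: the dimethyl ketal at C7 and the carbonyl oxygen at C4a. Both leave, as methanol and water, in the operation that rearomatises the ring.
4. Forward order: the furan ring is bought as a benzofuran-3(2H)-one and aromatised; the 1,1-dimethylallyl group comes from the Claisen step; the quinone-ketal ring is joined at C2; the pyran ring closes last; then deprotection.
5. Stereochemistry: the target has no stereocentre. Centres that appear in transit are racemic and are erased.

Key step: step 8

Assumption: 4,6-dihydroxy-1-benzofuran-3(2H)-one and 4-chloro-2-methylbutan-2-ol are taken as catalogue chemicals. Chroman numbering (O1, C2–C4, C4a, C5–C8, C8a) is used for the six-membered ring that becomes the chroman carbocycle.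

Step 1
Reactants: 1 2-bromo-4-methoxyphenol
Product: 2 2-bromo-4,4-dimethoxycyclohexa-2,5-dien-1-one
Conditions: PhI(OAc)2 (1.1 equiv), MeOH, 0 °C to rt
Reagents that add atoms: methanol, CO
Why: Oxidative dearomatisation of a p-alkoxyphenol with a trivalent iodine reagent, in which the cationic intermediate is best stabilised at the methoxy-bearing para carbon and captures methanol there to give the quinone monoketal.

Step 2
Reactants: 3 4,6-dihydroxy-1-benzofuran-3(2H)-one
Product: 4 4-hydroxy-6-[(3-methylbut-2-en-1-yl)oxy]-1-benzofuran-3(2H)-one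
Conditions: prenyl bromide (1.0 equiv), K2CO3 (1.1 equiv), acetone, reflux
Reagents that add atoms: prenyl bromide (1-bromo-3-methylbut-2-ene), CC(C)=CCBr
Why: Williamson etherification that should pick the 6-OH, which is para to the carbonyl-bearing carbon C3a (most acidic) and unhindered, while the 4-OH is hydrogen-bonded to the C3 carbonyl.

Step 3
Reactants: 4 4-hydroxy-6-[(3-methylbut-2-en-1-yl)oxy]-1-benzofuran-3(2H)-one
Product: 5 4-(methoxymethoxy)-6-[(3-methylbut-2-en-1-yl)oxy]-1-benzofuran-3(2H)-one
Conditions: MOMCl, i-Pr2NEt, CH2Cl2, 0 °C to rt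
Reagents that add atoms: chloromethyl methyl ether (MOMCl), COCCl
Why: O-alkylation of the remaining phenol with a very reactive α-chloro ether (MOM protection) under an amine base too weak to enolise C2 of the ketone.

Step 4
Reactants: 5 4-(methoxymethoxy)-6-[(3-methylbut-2-en-1-yl)oxy]-1-benzofuran-3(2H)-one
Product: 7 4-(methoxymethoxy)-6-[(3-methylbut-2-en-1-yl)oxy]-1-benzofuran, via benzylic alcohol 6 (not isolated)
Conditions: NaBH4, MeOH/THF, 0 °C to rt; then 1 M aq HCl, rt
Reagents that add atoms: none
Why: Hydride reduction of the aryl ketone, followed by acid-promoted elimination of water from a benzylic alcohol activated by ortho and para alkoxy groups and driven by formation of the aromatic furan ring (benzofuranone-to-benzofuran conversion).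

Step 5
Reactants: 7 4-(methoxymethoxy)-6-[(3-methylbut-2-en-1-yl)oxy]-1-benzofuran
Product: 9 4-(methoxymethoxy)-7-(2-methylbut-3-en-2-yl)-1-benzofuran-6-ol, via ortho-dienone 8 (not isolated)
Conditions: PhNEt2, 200 °C, sealed tube, Ar
Reagents that add atoms: none
Why: Aromatic Claisen rearrangement ([3,3] shift, then tautomerisation) inverts the prenyl unit into the 1,1-dimethylallyl group; the para position C3a is a ring-fusion carbon, so no Cope relay can end there, and C7 should win over C5 because the C6–C7 bond has the higher double-bond character in benzofuran and C7 is flanked only by the tied-back ring oxygen, whereas C5 is shielded by the 4-OMOM group.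

Step 6
Reactants: 9 4-(methoxymethoxy)-7-(2-methylbut-3-en-2-yl)-1-benzofuran-6-ol
Product: 10 4,6-bis(methoxymethoxy)-7-(2-methylbut-3-en-2-yl)-1-benzofuran
Conditions: NaH, MOMCl, DMF, 0 °C to rt
Reagents that add atoms: chloromethyl methyl ether (MOMCl), COCCl
Why: Williamson-type O-alkylation of the hindered phenoxide with the small, reactive MOMCl removes the last acidic proton before the organometallic steps.

Step 7
Reactants: 10 4,6-bis(methoxymethoxy)-7-(2-methylbut-3-en-2-yl)-1-benzofuran; 2 2-bromo-4,4-dimethoxycyclohexa-2,5-dien-1-one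
Product: 13 2-[4,6-bis(methoxymethoxy)-7-(2-methylbut-3-en-2-yl)-1-benzofuran-2-yl]-4,4-dimethoxycyclohexa-2,5-dien-1-one, via 2-lithiobenzofuran 11 (not isolated), via benzofuranylzinc chloride 12 (not isolated)
Conditions: n-BuLi (1.05 equiv), THF, −78 °C; ZnCl2, −78 °C to rt; 2, Pd(OAc)2 (5 mol %), SPhos (10 mol %), THF, rt to 45 °C
Reagents that add atoms: none
Why: Deprotonation of the most acidic C–H of the benzofuran (C2–H), transmetalation to zinc and Negishi coupling with the α-bromoenone unit of 2 under zerovalent palladium join the halves under neutral conditions that the acid-labile ketal and the dienone tolerate.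

Step 8
Reactants: 13 2-[4,6-bis(methoxymethoxy)-7-(2-methylbut-3-en-2-yl)-1-benzofuran-2-yl]-4,4-dimethoxycyclohexa-2,5-dien-1-one; 14 4-chloro-2-methylbutan-2-ol
Product: 19 5-[4,6-bis(methoxymethoxy)-7-(2-methylbut-3-en-2-yl)-1-benzofuran-2-yl]-2,2-dimethylchroman-7-ol, via dimagnesium reagent 15 (not isolated), via quinol ketal 16 (not isolated), via quinol dienone 17 (not isolated), via oxa-Michael adduct 18 (not isolated)
Conditions: 14, MeMgCl (1.0 equiv), THF, −20 °C, then Mg turnings, BrCH2CH2Br (cat.), reflux; added to 13, LaCl3·2LiCl, THF, −78 to −20 °C; then 2 M aq HCl, THF, 0 °C to rt, same flask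
Reagents that add atoms: water, O
Why: Proposed new method: the carbanion end of 15 adds 1,2 to the only free carbonyl of 13, the future C4a (the future C7 is masked as its ketal, and LaCl3·2LiCl favours carbonyl over conjugate attack), which forms the C4–C4a bond and gives 16. Aqueous acid then hydrolyses the ketal to the cross-conjugated dienone 17, the tertiary hydroxyl adds to the protonated dienone at the unsubstituted β-carbon C8a to form the O1–C8a bond, and adduct 18 (through its dienol, formally a hydrate of the arene) ionises at C4a, loses water and a proton and ends as the C7 phenol 19. The closest known reaction types are the 1,2-addition of organometallics to quinone monoketals, the oxa-Michael closure of side-chain alcohols onto p-quinols and the acid dehydration of 4-hydroxycyclohexenones to phenols; new is their merger, by means of a C,O-dianion, into a one-flask chroman annulation. The pyran ring closes 6-exo-trig, helped by the gem-dimethyl group. The stereocentres at C4a (16, 17) and at C4a and C8a (18, cis fusion expected) form as racemates and vanish on aromatisation, so none needs control. Site selectivity of the C–O bond rests on the benzofuran at C5: attack there is hindered, reversible and leads to a carbon without hydrogen that cannot aromatise, so only the C8a channel is drained, while the large excess of water lets ketal hydrolysis outrun closure and leaves O7 as free phenol.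

Step 9
Reactants: 19 5-[4,6-bis(methoxymethoxy)-7-(2-methylbut-3-en-2-yl)-1-benzofuran-2-yl]-2,2-dimethylchroman-7-ol
Product: 20 2-(7-hydroxy-2,2-dimethylchroman-5-yl)-7-(2-methylbut-3-en-2-yl)-1-benzofuran-4,6-diol (target)
Conditions: HCl (cat., from 3 M aq), MeOH, 45 °C
Reagents that add atoms: none
Why: Acid-catalysed acetal exchange (MOM cleavage) in methanol, which should spare the monosubstituted vinyl group (protonated far more slowly than an acetal) and the chroman ether; any MOM loss already suffered in step 8 is harmless here.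

**Compound list**
1 | 2-bromo-4-methoxyphenol | COc1ccc(O)c(Br)c1 | starting material
2 | 2-bromo-4,4-dimethoxycyclohexa-2,5-dien-1-one | COC1(OC)C=CC(=O)C(Br)=C1 | intermediate
3 | 4,6-dihydroxy-1-benzofuran-3(2H)-one | O=C1COc2cc(O)cc(O)c12 | starting material
4 | 4-hydroxy-6-[(3-methylbut-2-en-1-yl)oxy]-1-benzofuran-3(2H)-one | CC(C)=CCOc1cc(O)c2C(=O)COc2c1 | intermediate
5 | 4-(methoxymethoxy)-6-[(3-methylbut-2-en-1-yl)oxy]-1-benzofuran-3(2H)-one | CC(C)=CCOc1cc(OCOC)c2C(=O)COc2c1 | intermediate
6 | 4-(methoxymethoxy)-6-[(3-methylbut-2-en-1-yl)oxy]-2,3-dihydro-1-benzofuran-3-ol (racemic, not isolated) | CC(C)=CCOc1cc(OCOC)c2C(O)COc2c1 | intermediate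
7 | 4-(methoxymethoxy)-6-[(3-methylbut-2-en-1-yl)oxy]-1-benzofuran | CC(C)=CCOc1cc(OCOC)c2ccoc2c1 | intermediate
8 | 4-(methoxymethoxy)-7-(2-methylbut-3-en-2-yl)-1-benzofuran-6(7H)-one (racemic, not isolated) | C=CC(C)(C)C1C(=O)C=C(OCOC)c2ccoc12 | intermediate
9 | 4-(methoxymethoxy)-7-(2-methylbut-3-en-2-yl)-1-benzofuran-6-ol | C=CC(C)(C)c1c(O)cc(OCOC)c2ccoc12 | intermediate
10 | 4,6-bis(methoxymethoxy)-7-(2-methylbut-3-en-2-yl)-1-benzofuran | C=CC(C)(C)c1c(OCOC)cc(OCOC)c2ccoc12 | intermediate
11 | [4,6-bis(methoxymethoxy)-7-(2-methylbut-3-en-2-yl)-1-benzofuran-2-yl]lithium (not isolated) | [Li]c1cc2c(OCOC)cc(OCOC)c(C(C)(C)C=C)c2o1 | intermediate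
12 | [4,6-bis(methoxymethoxy)-7-(2-methylbut-3-en-2-yl)-1-benzofuran-2-yl]zinc chloride (not isolated) | Cl[Zn]c1cc2c(OCOC)cc(OCOC)c(C(C)(C)C=C)c2o1 | intermediate
13 | 2-[4,6-bis(methoxymethoxy)-7-(2-methylbut-3-en-2-yl)-1-benzofuran-2-yl]-4,4-dimethoxycyclohexa-2,5-dien-1-one | C=CC(C)(C)c1c(OCOC)cc(OCOC)c2cc(C3=CC(OC)(OC)C=CC3=O)oc12 | intermediate
14 | 4-chloro-2-methylbutan-2-ol | CC(C)(O)CCCl | starting material
15 | [3-(chloromagnesiooxy)-3-methylbutyl]magnesium chloride (not isolated) | CC(C)(CC[Mg]Cl)O[Mg]Cl | intermediate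
16 | 2-[4,6-bis(methoxymethoxy)-7-(2-methylbut-3-en-2-yl)-1-benzofuran-2-yl]-1-(3-hydroxy-3-methylbutyl)-4,4-dimethoxycyclohexa-2,5-dien-1-ol (racemic, drawn protonated, not isolated) | C=CC(C)(C)c1c(OCOC)cc(OCOC)c2cc(C3=CC(OC)(OC)C=CC3(O)CCC(C)(C)O)oc12 | intermediate
17 | 3-[4,6-bis(methoxymethoxy)-7-(2-methylbut-3-en-2-yl)-1-benzofuran-2-yl]-4-hydroxy-4-(3-hydroxy-3-methylbutyl)cyclohexa-2,5-dien-1-one (racemic, not isolated) | C=CC(C)(C)c1c(OCOC)cc(OCOC)c2cc(C3=CC(=O)C=CC3(O)CCC(C)(C)O)oc12 | intermediate
18 | 5-[4,6-bis(methoxymethoxy)-7-(2-methylbut-3-en-2-yl)-1-benzofuran-2-yl]-4a-hydroxy-2,2-dimethyl-3,4,4a,8a-tetrahydro-2H-chromen-7(8H)-one (racemic, cis fusion expected, not isolated) | C=CC(C)(C)c1c(OCOC)cc(OCOC)c2cc(C3=CC(=O)CC4OC(C)(C)CCC34O)oc12 | intermediate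
19 | 5-[4,6-bis(methoxymethoxy)-7-(2-methylbut-3-en-2-yl)-1-benzofuran-2-yl]-2,2-dimethylchroman-7-ol | C=CC(C)(C)c1c(OCOC)cc(OCOC)c2cc(-c3cc(O)cc4c3CCC(C)(C)O4)oc12 | intermediate
20 | 2-(7-hydroxy-2,2-dimethylchroman-5-yl)-7-(2-methylbut-3-en-2-yl)-1-benzofuran-4,6-diol | C=CC(C)(C)c1c(O)cc(O)c2cc(-c3cc(O)cc4c3CCC(C)(C)O4)oc12 | target

**Count**
Total steps: 9. Longest linear sequence: 8 (steps 2 to 9, from 3).

**Steps most likely to fail**

Step 8. Four processes could spoil it:
- electron transfer or conjugate addition of the Grignard reagent in place of 1,2-addition;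
- ring closure from the methoxy-oxocarbenium ion before hydrolysis, which would leave O7 methylated;
- a 1,2-shift of the side chain (dienone–phenol pathway) ahead of the oxa-Michael closure;
- sluggish dehydration.

The fallback sets out from 10 (as its zinc reagent 12) and comes back at 20. It makes the pyran ring first, by the classical phenol route. Commercial 5-bromobenzene-1,3-diol is treated with 2-methylbut-3-en-2-ol and BF3·OEt2 in dioxane. Friedel–Crafts prenylation para to one hydroxyl gives 5-bromo-4-(3-methylbut-2-en-1-yl)benzene-1,3-diol F1. This cyclises under the acid to 5-bromo-2,2-dimethylchroman-7-ol F2, and material from alkylation between the two hydroxyls has to be separated off. MOMCl and i-Pr2NEt give 5-bromo-7-(methoxymethoxy)-2,2-dimethylchroman F3. Negishi coupling of 12 with F3 (Pd(OAc)2, SPhos, THF, 50 °C) gives 5-[4,6-bis(methoxymethoxy)-7-(2-methylbut-3-en-2-yl)-1-benzofuran-2-yl]-7-(methoxymethoxy)-2,2-dimethylchroman F4. HCl in MeOH, as in step 9, converts F4 into 20.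

Step 5. The risks are poor site selectivity between C5 and C7, and thermal addition of the freed phenol to the vinyl group.

The fallback sets out from 3 and comes back at 10. It replaces the sigmatropic shift by a cross-coupling. MOMCl and i-Pr2NEt protect both hydroxyls to give 4,6-bis(methoxymethoxy)-1-benzofuran-3(2H)-one F5. Electrophilic iodination (NIS, MeCN, 0 °C) at the less hindered position next to the ring oxygen gives 7-iodo-4,6-bis(methoxymethoxy)-1-benzofuran-3(2H)-one F6. NaBH4 gives 7-iodo-4,6-bis(methoxymethoxy)-2,3-dihydro-1-benzofuran-3-ol F7, which loses water on treatment with dilute HCl to give 7-iodo-4,6-bis(methoxymethoxy)-1-benzofuran F8. A γ-selective Suzuki–Miyaura allylation with 3-methylbut-2-enylboronic acid pinacol ester (Pd(OAc)2, bulky biarylphosphine, K3PO4, THF/H2O) then places the 1,1-dimethylallyl group at C7 and gives 10.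

Step 7. The risks are competing ortho-lithiation at C5 between the two MOM ethers, slow oxidative addition, and decay of the bromodienone under the coupling conditions.

The fallback sets out from 10 and 1 and comes back at 13. It forms the ring–ring bond at the phenol oxidation level and moves the dearomatisation behind it. C2-selective C–H borylation of 10 ([Ir(OMe)(cod)]2, dtbpy, B2pin2, THF, rt) gives 2-[4,6-bis(methoxymethoxy)-7-(2-methylbut-3-en-2-yl)-1-benzofuran-2-yl]-4,4,5,5-tetramethyl-1,3,2-dioxaborolane F9. Suzuki–Miyaura coupling with 1 (Pd(dppf)Cl2, K2CO3, dioxane/H2O, 80 °C) gives 2-[4,6-bis(methoxymethoxy)-7-(2-methylbut-3-en-2-yl)-1-benzofuran-2-yl]-4-methoxyphenol F10. PhI(OAc)2 in MeOH at 0 °C, as in step 1, converts F10 into 13.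

**Further compounds**
F1 | step 8 | 5-bromo-4-(3-methylbut-2-en-1-yl)benzene-1,3-diol | CC(C)=CCc1c(O)cc(O)cc1Br
F2 | step 8 | 5-bromo-2,2-dimethylchroman-7-ol | CC1(C)CCc2c(Br)cc(O)cc2O1
F3 | step 8 | 5-bromo-7-(methoxymethoxy)-2,2-dimethylchroman | CC1(C)CCc2c(Br)cc(OCOC)cc2O1
F4 | step 8 | 5-[4,6-bis(methoxymethoxy)-7-(2-methylbut-3-en-2-yl)-1-benzofuran-2-yl]-7-(methoxymethoxy)-2,2-dimethylchroman | C=CC(C)(C)c1c(OCOC)cc(OCOC)c2cc(-c3cc(OCOC)cc4c3CCC(C)(C)O4)oc12
F5 | step 5 | 4,6-bis(methoxymethoxy)-1-benzofuran-3(2H)-one | COCOc1cc(OCOC)c2C(=O)COc2c1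
F6 | step 5 | 7-iodo-4,6-bis(methoxymethoxy)-1-benzofuran-3(2H)-one | COCOc1cc(OCOC)c2C(=O)COc2c1I
F7 | step 5 | 7-iodo-4,6-bis(methoxymethoxy)-2,3-dihydro-1-benzofuran-3-ol | COCOc1cc(OCOC)c2C(O)COc2c1I
F8 | step 5 | 7-iodo-4,6-bis(methoxymethoxy)-1-benzofuran | COCOc1cc(OCOC)c2ccoc2c1I
F9 | step 7 | 2-[4,6-bis(methoxymethoxy)-7-(2-methylbut-3-en-2-yl)-1-benzofuran-2-yl]-4,4,5,5-tetramethyl-1,3,2-dioxaborolane | C=CC(C)(C)c1c(OCOC)cc(OCOC)c2cc(B3OC(C)(C)C(C)(C)O3)oc12
F10 | step 7 | 2-[4,6-bis(methoxymethoxy)-7-(2-methylbut-3-en-2-yl)-1-benzofuran-2-yl]-4-methoxyphenol | C=CC(C)(C)c1c(OCOC)cc(OCOC)c2cc(-c3cc(OC)ccc3O)oc12
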